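Numbering: ring B = C1–C6 (C2–Br, C3 carbinol with methyl C15, spiro C6); ring A = C6–C11 (C7=C14H2, C10–Br, C11 gem-dimethyl).
Enabling feature: C7 and C10 both derive from ketones that stand 1,4 across ring A, each flanked by a quaternary carbon (C6, C11), so in the ring-opened bis(methyl ketone) only C8 and C9 can enolise and can be joined by oxidation of the bis-enolate.
Cuts (retro): C10–Br and C7=C14 back to the C7/C10 diketone; C2–Br/C3–O back to the C2=C3 alkene; C8–C9 (ring A); the two acetyl C–CH3 bonds (C7–C8, C9–C10); C4–C5 and C1–C6 (Diels–Alder, ring B).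
Forward: the C6–C11 bond is already in the dienophile; ring B is made first (Diels–Alder with isoprene), ring A second (C8–C9 coupling), then bromoketal, C7 methylenation and C10 bromide.
Stereochemistry: C6 from the oxazaborolidinium-catalysed Diels–Alder reaction; C2 and C3 from an anti bromoketalisation that delivers the C7 carbonyl oxygen to C3 on its own face; C10 from a Corey–Bakshi–Shibata reduction followed by Appel inversion.
C10 receives its configuration only after the ketal is opened, because the ketal carbon forms as two epimers that hold ring A in opposite chairs.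

Key step: step 6

Assumption: the cationic oxazaborolidine from (S)-diphenylprolinol is taken to deliver isoprene to the face of enal 4 that gives (S)-6, following the usual formyl C–H···O binding model for 2-substituted acroleins; should the adduct prove to be (R)-6, the catalyst from (R)-diphenylprolinol is used without other change.

Step 1
Reactants: 1 methyl 2,2-dimethylpent-4-enoate
Product: 3 methyl 2,2-dimethyl-4-oxobutanoate, via ozonide 2 (not isolated)
Conditions: O3, CH2Cl2, −78 °C; then Me2S, −78 → 23 °C
Reagents that add atoms: ozone, [O-][O+]=O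
Why: Ozonolysis with reductive work-up cuts the terminal alkene to the C7 aldehyde, and the quaternary ester is inert to ozone and Me2S.

Step 2
Reactants: 3 methyl 2,2-dimethyl-4-oxobutanoate
Product: 4 methyl 3-formyl-2,2-dimethylbut-3-enoate
Conditions: 37% aq. CH2O, pyrrolidine (10 mol%), propanoic acid (10 mol%), i-PrOH, 45 °C
Reagents that add atoms: formaldehyde, C=O
Why: Amine-catalysed Mannich condensation with formaldehyde followed by β-elimination (α-methylenation of an aldehyde) can take place only at the single α-CH2 of 3 and gives the 2-substituted acrolein that already carries the C6–C11 bond.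

Step 3
Reactants: 4 methyl 3-formyl-2,2-dimethylbut-3-enoate; 5 isoprene
Product: 6 methyl 2-[(1S)-1-formyl-4-methylcyclohex-3-en-1-yl]-2-methylpropanoate
Conditions: 5 (5 equiv), (S)-3,3-diphenyl-1-(2-methylphenyl)tetrahydro-1H,3H-pyrrolo[1,2-c][1,3,2]oxazaborole (20 mol%), Tf2NH (17 mol%), CH2Cl2, −78 → −40 °C
Reagents that add atoms: none
Why: Lewis acid-catalysed Diels–Alder reaction of a 2-substituted acrolein with isoprene, in which the "para" orientation places C6 opposite the methyl-bearing C3 and the protonated oxazaborolidine, holding the formyl group by B–O coordination and a formyl C–H···O contact, screens one face of the enal so that C6 should be set as S.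

Step 4
Reactants: 6 methyl 2-[(1S)-1-formyl-4-methylcyclohex-3-en-1-yl]-2-methylpropanoate
Product: 8 3-[(1S)-1-(1-hydroxyethyl)-4-methylcyclohex-3-en-1-yl]-3-methylbutan-2-one (both carbinol epimers; open form of its lactol), via lactone 7 (not isolated)
Conditions: MeMgBr (1.1 equiv), THF, −78 → 23 °C; then MeLi (1.2 equiv), −78 °C; aq. NH4Cl
Reagents that add atoms: methylmagnesium bromide, C[Mg]Br; methyllithium, [Li]C
Why: Grignard addition to the aldehyde gives an alkoxide that closes onto the neighbouring ester (five-membered ring, gem-dimethyl effect) to lactone 7, and a single addition of MeLi to this hindered lactone at −78 °C stops at the lithium hemiketal, so C10 ends at the methyl ketone level without over-addition.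

Step 5
Reactants: 8 3-[(1S)-1-(1-hydroxyethyl)-4-methylcyclohex-3-en-1-yl]-3-methylbutan-2-one
Product: 9 3-[(1S)-1-acetyl-4-methylcyclohex-3-en-1-yl]-3-methylbutan-2-one
Conditions: Dess–Martin periodinane, CH2Cl2, 23 °C
Reagents that add atoms: none
Why: Dess–Martin oxidation of the secondary carbinol, reached through the open hydroxy ketone form of the lactol, should give the 1,4-diketone, which cannot dehydrate to a furan because C6 and C11 carry no hydrogen.

Step 6
Reactants: 9 3-[(1S)-1-acetyl-4-methylcyclohex-3-en-1-yl]-3-methylbutan-2-one
Product: 11 (6S)-3,11,11-trimethylspiro[5.5]undec-2-ene-7,10-dione, via bis-enolate 10 (not isolated)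
Conditions: LiN(i-Pr)2 (2.3 equiv), THF, −78 °C, 9 added over 1 h; then cannulated slowly into CuCl2 (2.5 equiv), DMF, −78 → 0 °C, final 0.005 M
Reagents that add atoms: none
Why: Two equivalents of LiN(i-Pr)2 remove one proton from each acetyl methyl group, the only enolisable positions because C6 and C11 are quaternary, and give bis-enolate 10. CuCl2 (divalent copper) takes one electron from an enolate to give an α-keto radical at C8, which adds to the CH2 terminus (C9) of the second enolate, and the resulting ketyl-type radical anion is oxidised by a second CuCl2 to the C10 ketone. The closest known reaction type is the oxidative coupling of ketone lithium enolates to 1,4-diketones with CuCl2 or FeCl3, including intramolecular closures of diketone bis-enolates. Ring A closes in a 6-endo-trig mode with respect to the C9=C10 enolate, the matched polarity (electrophilic radical, electron-rich enolate carbon) directing attack to carbon and not to oxygen. No stereocentre is formed, and C6, having no α-hydrogen, cannot epimerise. The step needs ring closure to beat dimerisation and the five-membered aldol; full double deprotonation before any oxidant is present, the vicinal quaternary carbons C6/C11 that hold the two enolate termini close together, and slow addition to the oxidant at high dilution should secure this.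

Step 7
Reactants: 11 (6S)-3,11,11-trimethylspiro[5.5]undec-2-ene-7,10-dione
Product: 12 (2R,3R,6S)-2-bromo-7-methoxy-3,11,11-trimethyl-3,7-epoxyspiro[5.5]undecan-10-one (both C7 epimers)
Conditions: NBS (1.05 equiv), MeOH (3 equiv), NaHCO3, CH2Cl2, −20 → 0 °C, dark
Reagents that add atoms: N-bromosuccinimide, O=C1CCC(=O)N1Br; methanol, CO
Why: Bromoketalisation (haloetherification with carbonyl participation): NBS forms the C2–C3 bromonium ion reversibly on either face, but only the ion on the face away from C7 is opened at the tertiary C3 by the C7 carbonyl oxygen through a boat of ring B (a 2-oxabicyclo[2.2.2]octane, as in cineole-forming haloetherifications), and methanol caps the oxocarbenium ion, so Br (C2, R) and O (C3, R) are set anti to each other with oxygen on the C7 face, while the C10 carbonyl, which could reach C3 only through a seven-membered bridge, stays free.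

Step 8
Reactants: 12 (2R,3R,6S)-2-bromo-7-methoxy-3,11,11-trimethyl-3,7-epoxyspiro[5.5]undecan-10-one
Product: 14 (2R,3R,6S)-2-bromo-3,10-dihydroxy-3,11,11-trimethylspiro[5.5]undecan-7-one (both C10 epimers), via ketal alcohol 13 (not isolated)
Conditions: NaBH4, MeOH, 0 °C; then 2 M HCl, THF, 23 °C
Reagents that add atoms: water, O
Why: Borohydride reduction of the only free ketone and acid hydrolysis of the mixed ketal exchange the roles of the two carbonyl carbons, C10 now being masked as a carbinol (its configuration is immaterial, since the two ketal epimers hold ring A in opposite chairs and the carbinol is reoxidised in step 10) while C7 returns as the ketone beside the free trans-bromohydrin, which meets no base in any later step.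

Step 9
Reactants: 14 (2R,3R,6S)-2-bromo-3,10-dihydroxy-3,11,11-trimethylspiro[5.5]undecan-7-one
Product: 15 (2R,3R,6R)-2-bromo-3,11,11-trimethyl-7-methylidenespiro[5.5]undecane-3,10-diol (both C10 epimers)
Conditions: Cp2TiMe2 (5 equiv), toluene/THF, 75 °C, dark
Reagents that add atoms: dimethyltitanocene, C[Ti](C)(C1C=CC=C1)C1C=CC=C1
Why: Petasis methylenation, in which Cp2Ti=CH2 formed on heating olefinates the hindered C7 ketone under non-basic conditions that spare the trans-bromohydrin (no epoxide closure), the excess reagent covering the two hydroxyl groups as titanium alkoxides that are cleaved on work-up.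

Step 10
Reactants: 15 (2R,3R,6R)-2-bromo-3,11,11-trimethyl-7-methylidenespiro[5.5]undecane-3,10-diol
Product: 16 (2R,3R,6R)-2-bromo-3-hydroxy-3,11,11-trimethyl-7-methylidenespiro[5.5]undecan-10-one
Conditions: Dess–Martin periodinane, CH2Cl2, 23 °C
Reagents that add atoms: none
Why: Dess–Martin oxidation converts the secondary C10 carbinol (both epimers) into the ketone and cannot touch the tertiary C3 carbinol, the bromide or the 1,1-disubstituted alkene.

Step 11
Reactants: 16 (2R,3R,6R)-2-bromo-3-hydroxy-3,11,11-trimethyl-7-methylidenespiro[5.5]undecan-10-one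
Product: 17 (2R,3R,6R,10R)-2-bromo-3,11,11-trimethyl-7-methylidenespiro[5.5]undecane-3,10-diol
Conditions: (S)-1-methyl-3,3-diphenyltetrahydro-1H,3H-pyrrolo[1,2-c][1,3,2]oxazaborole (1.0 equiv), catecholborane (3 equiv), toluene, −40 °C; then MeOH, pH 7 buffer
Reagents that add atoms: none
Why: Corey–Bakshi–Shibata reduction, in which the quaternary C11 acts as the large and C9H2 as the small substituent so that the (S)-catalyst should deliver hydride to give the 10R alcohol (the sense known for tert-alkyl methyl ketones), ring A being free to adopt whichever chair suits the catalyst and catecholborane leaving the alkene alone.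

Step 12
Reactants: 17 (2R,3R,6R,10R)-2-bromo-3,11,11-trimethyl-7-methylidenespiro[5.5]undecane-3,10-diol
Product: 18 (2R,3R,6R,10S)-2,10-dibromo-3,11,11-trimethyl-7-methylidenespiro[5.5]undecan-3-ol (CNP0114057.1)
Conditions: PPh3 (3 equiv), CBr4 (3 equiv), 2,6-lutidine, toluene, 23 → 60 °C
Reagents that add atoms: carbon tetrabromide, BrC(Br)(Br)Br
Why: Appel reaction, in which bromide displaces the oxyphosphonium group with inversion (SN2) from the chair of ring A that holds this group axial, giving the equatorial 10S bromide, while the tertiary C3 hydroxyl is too hindered to be substituted and is returned on work-up.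

Compound list
1 | methyl 2,2-dimethylpent-4-enoate | C=CCC(C)(C)C(=O)OC | starting material
2 | methyl 2-methyl-2-(1,2,4-trioxolan-3-ylmethyl)propanoate (ozonide) | COC(=O)C(C)(C)CC1OCOO1 | intermediate
3 | methyl 2,2-dimethyl-4-oxobutanoate | COC(=O)C(C)(C)CC=O | intermediate
4 | methyl 3-formyl-2,2-dimethylbut-3-enoate | C=C(C=O)C(C)(C)C(=O)OC | intermediate
5 | isoprene | C=CC(C)=C | starting material
6 | methyl 2-[(1S)-1-formyl-4-methylcyclohex-3-en-1-yl]-2-methylpropanoate | O=C[C@]1(CCC(C)=CC1)C(C)(C)C(=O)OC | intermediate
7 | (5S)-1,4,4,8-tetramethyl-2-oxaspiro[4.5]dec-7-en-3-one (both C1 epimers) | CC1OC(=O)C(C)(C)[C@@]12CCC(C)=CC2 | intermediate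
8 | 3-[(1S)-1-(1-hydroxyethyl)-4-methylcyclohex-3-en-1-yl]-3-methylbutan-2-one (both carbinol epimers; in equilibrium with its cyclic hemiketal) | CC(O)[C@]1(CCC(C)=CC1)C(C)(C)C(C)=O | intermediate
9 | 3-[(1S)-1-acetyl-4-methylcyclohex-3-en-1-yl]-3-methylbutan-2-one | CC(=O)[C@]1(CCC(C)=CC1)C(C)(C)C(C)=O | intermediate
10 | dilithium bis-enolate of 9 (both acetyl groups as CH2=C(OLi)) | C=C(O[Li])[C@]1(CCC(C)=CC1)C(C)(C)C(=C)O[Li] | intermediate
11 | (6S)-3,11,11-trimethylspiro[5.5]undec-2-ene-7,10-dione | O=C1CCC(=O)C(C)(C)[C@@]12CCC(C)=CC2 | intermediate
12 | (2R,3R,6S)-2-bromo-7-methoxy-3,11,11-trimethyl-3,7-epoxyspiro[5.5]undecan-10-one (both C7 epimers) | COC12CCC(=O)C(C)(C)[C@]1(CC[C@@]3(C)O2)C[C@H]3Br | intermediate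
13 | (2R,3R,6S)-2-bromo-7-methoxy-3,11,11-trimethyl-3,7-epoxyspiro[5.5]undecan-10-ol (C7 and C10 epimers) | COC12CCC(O)C(C)(C)[C@]1(CC[C@@]3(C)O2)C[C@H]3Br | intermediate
14 | (2R,3R,6S)-2-bromo-3,10-dihydroxy-3,11,11-trimethylspiro[5.5]undecan-7-one (both C10 epimers) | O=C1CCC(O)C(C)(C)[C@@]12CC[C@@](C)(O)[C@H](Br)C2 | intermediate
15 | (2R,3R,6R)-2-bromo-3,11,11-trimethyl-7-methylidenespiro[5.5]undecane-3,10-diol (both C10 epimers; the C6 descriptor changes by the priority rules only) | C=C1CCC(O)C(C)(C)[C@@]12CC[C@@](C)(O)[C@H](Br)C2 | intermediate
16 | (2R,3R,6R)-2-bromo-3-hydroxy-3,11,11-trimethyl-7-methylidenespiro[5.5]undecan-10-one | C=C1CCC(=O)C(C)(C)[C@@]12CC[C@@](C)(O)[C@H](Br)C2 | intermediate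
17 | (2R,3R,6R,10R)-2-bromo-3,11,11-trimethyl-7-methylidenespiro[5.5]undecane-3,10-diol | C=C1CC[C@@H](O)C(C)(C)[C@@]12CC[C@@](C)(O)[C@H](Br)C2 | intermediate
18 | (2R,3R,6R,10S)-2,10-dibromo-3,11,11-trimethyl-7-methylidenespiro[5.5]undecan-3-ol | C=C1CC[C@H](Br)C(C)(C)[C@@]12CC[C@@](C)(O)[C@H](Br)C2 | target

Total step count: 12. Longest linear sequence: 12 steps (1 → 18; isoprene enters at step 3).

Steps most likely to fail

Step 6. The second deprotonation may lag behind the first, so that the mono-enolate closes the five-membered aldol, or the α-keto radical may be chlorinated or couple between molecules before ring A closes. Fallback, from 9 back to 11: soft enolisation of 9 with Me3SiOTf and Et3N in CH2Cl2 at 0 °C gives the bis(trimethylsilyl enol ether) F1, so that no free enolate ever faces a ketone. F1 is oxidised with (NH4)2Ce(NO3)6 and NaHCO3 in MeCN at −20 °C. The enol silane radical cation is captured by the second enol silane, a second oxidation and loss of both silyl groups follow, and the same C8–C9 bond is closed to give 11.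

Step 12. Elimination towards C9 or a 1,2-methyl shift from C11 may outrun substitution at the neopentylic carbon once the oxyphosphonium ion has formed. Fallback, from 17 back to 18: the secondary hydroxyl of 17 is converted with ClCH2SO2Cl and pyridine at 0 °C into the C10 chloromethanesulfonate F2, the tertiary hydroxyl being inert. This isolable leaving group for hindered secondary carbons ionises less readily than a triflate. F2 is displaced by LiBr in DMF at 50–80 °C with inversion to give 18.

Step 7. Capture of the bromonium ion by methanol from outside, on either face, may outrun the boat-shaped delivery of the C7 carbonyl oxygen, so that the C2/C3 configuration is lost and C7 stays unprotected. Fallback, from 11 back to 12: NBS in aqueous acetone at 0 °C opens the bromonium ion with water at C3 and gives both trans-bromohydrins, the (2R,3R,6S)-bromohydrin diketone F3 with the hydroxyl on the C7 face and its (2S,3S,6S)-diastereomer F4. Treatment of the mixture with pyridinium p-toluenesulfonate in MeOH closes only F3 to the bridged ketal 12, because only there can the C3 hydroxyl reach C7. F4 is then removed by chromatography and the route continues from 12.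

Further compounds
F1 | step 6 | [(1S)-4-methyl-1-(1-trimethylsilyloxyethenyl)cyclohex-3-en-1-yl]-substituted 3-methyl-2-trimethylsilyloxybut-1-ene, the bis(trimethylsilyl enol ether) of 9 | C=C(O[Si](C)(C)C)[C@]1(CCC(C)=CC1)C(C)(C)C(=C)O[Si](C)(C)C
F2 | step 12 | (2R,3R,6R,10R)-2-bromo-3-hydroxy-3,11,11-trimethyl-7-methylidenespiro[5.5]undecan-10-yl chloromethanesulfonate | C=C1CC[C@@H](OS(=O)(=O)CCl)C(C)(C)[C@@]12CC[C@@](C)(O)[C@H](Br)C2
F3 | step 7 | (2R,3R,6S)-2-bromo-3-hydroxy-3,11,11-trimethylspiro[5.5]undecane-7,10-dione | O=C1CCC(=O)C(C)(C)[C@@]12CC[C@@](C)(O)[C@H](Br)C2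
F4 | step 7 | (2S,3S,6S)-2-bromo-3-hydroxy-3,11,11-trimethylspiro[5.5]undecane-7,10-dione | O=C1CCC(=O)C(C)(C)[C@@]12CC[C@](C)(O)[C@@H](Br)C2
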